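## The problem

Compound 25 is a 2,3-dihydrobenzofuran in which the benzene ring A (C3a to C7a) is fused to the oxygen ring B (O1, C2, C3); C2 carries the 3,4-dimethoxyphenyl ring C, C3 a methyl group, C7 a methoxy group and C5 an (E)-3-hydroxyprop-1-enyl chain. The only stereocentres are C2 (S) and C3 (S), which are adjacent and trans across ring B. C2 is at once a benzylic carbon of an electron-rich arene and an ether carbon, so it ionises under acid; this lets C2 settle trans to C3, but the same cation can lose H3 and erase C3. C3 therefore cannot be corrected later and has to be set by a reagent, and in an open chain it steers C2 only weakly. The conjugated allylic alcohol tolerates neither acid, hydrogenation nor peroxide, and a free para-hydroxybenzaldehyde would undergo Dakin oxidation, which together fix the order of the late steps. The enabling feature is that C2 is a lone methine whose three heavy neighbours are C3, C1' of ring C and O1, while C3 is a methine between C3a, the methyl carbon and C2. Each of these carbons can be brought to boron as a chlorocarbenoid carbon and then accept its second carbon group by migration. One molecule of dichloromethane can thus become C2, with both of its C–C bonds made by migration from boron and with boron left on C2 where O1 has to be attached.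

## Retrosynthesis

**Side chain.** Target 25 is traced to the ethyl cinnamate 24 by reduction, and 24 to aldehyde 23 by cutting the side-chain C=C bond (Wittig). Carrying the finished chain through the route would expose an allylic alcohol to organolithium reagents, hydrogenolysis and peroxide. The aldehyde carbon is already present in 5-bromovanillin 1, so nothing has to be added to ring A. The forward steps need only (E)-selectivity and 1,2-reduction.

**O1–C2.** In 23 the O1–C2 bond is cut, giving the open-chain phenol carbinol 21, whose aldehyde is still a dioxolane (the ring-closed acetal 22 forms first). Cutting C7a–O1 instead would need an aryl halide on ring A, which cannot coexist with the boron chemistry. Cutting O1–C2 leaves a carbinol, which is what a C–B bond gives on oxidation. The forward reaction must be a substitution by the phenol at C2 with inversion (Mitsunobu, 5-exo-tet). Because C3 is already fixed, any leakage through a C2 cation still leads mainly to the trans ring and not to the enantiomer.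

**C2–O from C2–B.** Carbinol 21 comes from the phenol boronic ester 20 by oxidation with retention, and 20 from the benzyl ether 19 by hydrogenolysis. The benzyl group is removed while C2 still carries boron, so no benzylic C–O bond at C2 is exposed to hydrogen. The aldehyde stays masked during the peroxide step. A methoxymethyl ether was rejected because its acid cleavage would act on an ionisable carbinol or unmask the aldehyde too early.

**C2–C3 and C2–C1' (key step).** In 19 both C–C bonds of C2 are cut, leading to the secondary benzylic boronic ester 13, the carbenoid 9 (made from dichloromethane 8) and the aryl Grignard reagent 15 (made from bromide 14). This removes a whole aryl ring and one stereocentre in a single operation. Cutting only C2–C1' (aryl addition to an aldehyde) would leave C2 to substrate control. The forward reaction must insert CHCl into the C3–B bond with retention at C3 and diol control at the new carbon, giving chloride 17, and then displace the chloride by aryl migration with inversion. With the (R,R)-diol 4 the chloride of 17 is (αS), aryl migration gives the (1R) centre of 19, oxidation retains it, and the Mitsunobu closure inverts it to (2S) of 25.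

**C3–C3a and C3–CH3.** Boronic ester 13 is cut at C3 in the same way, to the arylboronic ester 7, a second portion of carbenoid 9 and a methyl nucleophile. Aryl migration gives the (αS)-chloride 11, and methyl migration inverts it to the (S) centre that becomes C3 of 25. The same diol thus sets both centres, and the iteration needs no change of auxiliary.

**C–B and protecting groups.** Ester 7 comes from aryl bromide 3 by bromine–lithium exchange, borylation and esterification with diol 4. Bromide 3 comes from 1 through benzyl ether 2 and acetalisation. Ring A is bought with its complete oxygen pattern, with the bromine at the future C3a and the formyl group at C5.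

## Roads not taken

Alternative 1: Cut C2–C3 by carbene C–H insertion.
- Forward step: diazo ester A1, the 3,4-dimethoxybenzyl ether of an ortho-hydroxyaryl diazoacetate, would be decomposed by the chiral dirhodium tetracarboxylate Rh2(R-PTTL)4 (dirhodium tetrakis[N-phthaloyl-(R)-tert-leucinate]). The carbene at C3 inserts into the benzylic ether C–H bond and closes ring B as the cis ester A2.
- Merits: chirality comes from a catalyst, the ring and both stereocentres form in one step, and no cryogenic carbenoid is needed. In these respects it is better than the chosen plan.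
- Weak points: A2 is cis, so C3 must be epimerised by base, with a risk of retro-oxa-Michael ring opening that would scramble C2. The C3 ester then needs three reductive operations to become a methyl group, all in the presence of the aryl bromide. The chain must still be attached at C5 by a Heck-type coupling, and a diazo compound must be made and handled.
- Comparison: step counts are similar. The chosen plan brings C3 in as a methyl group in its final configuration, needs no epimerisation, and controls both centres by the same reagent, so errors appear as diastereomers.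

Alternative 2: Build ring A last.
- Forward step: lactone A3 carries both stereocentres and is converted into its silyl ketene acetal A4. A4 adds thermally across C3 and C6 of the bromopyrone ester A5. Decarboxylative cycloreversion and loss of the silyloxy group aromatise ring A to give A6.
- Merits: O1–C2 is never made by substitution at the ionisable benzylic carbon, and the late stage needs no organometallic reagent.
- Weak points: A6 carries bromine at C7 and an ester at C5. A hindered bromide ortho to the ring oxygen must be exchanged for methoxy, and the ester must be taken to the aldehyde oxidation state before the same Wittig and reduction endgame. The trans lactone A3 is itself an enantioselective synthesis of several steps, and the cycloaddition needs prolonged heating of an acid-sensitive ketene acetal.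
- Comparison: the chosen plan buys ring A with its full oxygen pattern in 1 and is shorter. It accepts in return two cryogenic homologations and a stoichiometric, recoverable chiral diol.

Alternative 3: Cut O1–C2 by anodic decarboxylation.
- Forward step: electrolysis of the carboxylate of acid A7 at a graphite anode would generate a C2 cation stabilised by ring C. The ortho phenol captures it trans to the C3 methyl, giving aldehyde A8, the same compound as 23.
- Merits: C2 need not be controlled in the precursor, the phenol needs no protecting group, and the endgame is shared with the chosen route. On protecting-group economy it is better.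
- Weak points: the free guaiacol-type phenol and ring C are oxidised at potentials near or below that of the carboxylate. The C2 cation can lose H3, which erodes the only stereocentre the precursor carries. The trans preference is a matter of degree, and A7 still needs an enantioselective synthesis of its C3 centre.
- Comparison: the chosen plan sets C2 by two stereospecific events (migration with inversion, substitution with inversion) and never places a cation next to C3.

Key step: step 7

Remark on the chemistry: the (R,R)-diol 4 is taken to direct the chloride to the (αS) configuration (Cl > C > B > H), the established sense for C2-symmetric (R,R)-1,2-diol boronic esters; all descriptors below follow from this.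

## Route

Step 1
Reactants: 1 5-bromovanillin (3-bromo-4-hydroxy-5-methoxybenzaldehyde)
Product: 2 4-(benzyloxy)-3-bromo-5-methoxybenzaldehyde
Conditions: BnBr, K2CO3, DMF, rt
Reagents that add atoms: benzyl bromide, BrCc1ccccc1
Why: Williamson etherification of the phenoxide. The benzyl ether survives organolithium and Grignard reagents and is later removed by neutral hydrogenolysis.

Step 2
Reactants: 2 4-(benzyloxy)-3-bromo-5-methoxybenzaldehyde
Product: 3 2-[4-(benzyloxy)-3-bromo-5-methoxyphenyl]-1,3-dioxolane
Conditions: HOCH2CH2OH, p-TsOH (cat.), toluene, reflux, Dean–Stark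
Reagents that add atoms: ethylene glycol, OCCO
Why: Acid-catalysed acetalisation with azeotropic removal of water. The dioxolane masks the aldehyde against n-BuLi, the carbenoid, the Grignard reagents and the later peroxide oxidation.

Step 3
Reactants: 3 2-[4-(benzyloxy)-3-bromo-5-methoxyphenyl]-1,3-dioxolane; 4 (1R,2R)-1,2-dicyclohexylethane-1,2-diol
Product: 7 (4R,5R)-2-[2-(benzyloxy)-5-(1,3-dioxolan-2-yl)-3-methoxyphenyl]-4,5-dicyclohexyl-1,3,2-dioxaborolane, via aryllithium 5 (not isolated), via lithium aryltriisopropoxyborate 6 (not isolated)
Conditions: n-BuLi, THF, −78 °C; B(OiPr)3, −78 °C to rt; then 4, AcOH, rt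
Reagents that add atoms: triisopropyl borate, CC(C)OB(OC(C)C)OC(C)C
Why: Bromine–lithium exchange at −78 °C is faster than any attack on the ether or acetal, and the borate traps aryllithium 5 as ate complex 6. On protonation the diol displaces isopropoxide to give the five-membered cyclic ester (borylation followed by transesterification).

Step 4
Reactants: 8 dichloromethane
Product: 9 dichloromethyllithium (cold THF solution for immediate use)
Conditions: n-BuLi (hexanes), THF, −100 °C
Reagents that add atoms: n-butyllithium, [Li]CCCC
Why: Lithiation of the acidic C–H bond of dichloromethane by n-butyllithium gives the α-chloro carbenoid, which persists only below about −90 °C. It is therefore made in the reaction flask immediately before use, once for step 5 and once again for step 7, and is never stored.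

Step 5
Reactants: 7 (4R,5R)-2-[2-(benzyloxy)-5-(1,3-dioxolan-2-yl)-3-methoxyphenyl]-4,5-dicyclohexyl-1,3,2-dioxaborolane; 9 dichloromethyllithium
Product: 13 (4R,5R)-2-[(1S)-1-[2-(benzyloxy)-5-(1,3-dioxolan-2-yl)-3-methoxyphenyl]ethyl]-4,5-dicyclohexyl-1,3,2-dioxaborolane, via lithium dichloromethylborate 10 (not isolated), via (S)-chlorobenzylboronic ester 11 (not isolated), via bromomagnesium methylborate 12 (not isolated)
Conditions: 9 in THF, −100 °C, add 7; ZnCl2, −100 °C to rt; then MeMgBr, −78 °C to rt
Reagents that add atoms: methylmagnesium bromide, C[Mg]Br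
Why: Matteson homologation: 9 adds to boron (10), and ZnCl2 promotes aryl migration with loss of chloride to give the (αS)-chloride 11 under control of the (R,R)-diol. Methyl migration in 12 then displaces the chloride with inversion, which sets the future C3 as (S).

Step 6
Reactants: 14 4-bromo-1,2-dimethoxybenzene
Product: 15 3,4-dimethoxyphenylmagnesium bromide (titrated THF solution)
Conditions: Mg, I2 (cat.), THF, 40 °C
Reagents that add atoms: magnesium, [Mg]
Why: Direct insertion of magnesium into the aryl bromide (Grignard formation). The methoxy groups are inert and the solution is used as such.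

Step 7
Reactants: 13 (4R,5R)-2-[(1S)-1-[2-(benzyloxy)-5-(1,3-dioxolan-2-yl)-3-methoxyphenyl]ethyl]-4,5-dicyclohexyl-1,3,2-dioxaborolane; 9 dichloromethyllithium; 15 3,4-dimethoxyphenylmagnesium bromide
Product: 19 (4R,5R)-2-[(1R,2R)-2-[2-(benzyloxy)-5-(1,3-dioxolan-2-yl)-3-methoxyphenyl]-1-(3,4-dimethoxyphenyl)propyl]-4,5-dicyclohexyl-1,3,2-dioxaborolane, via lithium dichloromethylborate 16 (not isolated), via (1S,2S)-1-chloropropylboronic ester 17 (not isolated), via bromomagnesium arylborate 18 (not isolated)
Conditions: 9 in THF, −100 °C, add 13; ZnCl2, −100 °C to rt; then 15 (excess), −78 °C to rt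
Reagents that add atoms: none
Why: Dichloromethyllithium 9 adds to the boron of 13 to give borate 16, and ZnCl2 then promotes 1,2-migration of C3 from boron to the carbenoid carbon with loss of one chloride, which forms C2–C3 with retention at the migrating centre and gives chloride 17. Addition of 15 to boron gives borate 18, in which the 3,4-dimethoxyphenyl group migrates antiperiplanar to the remaining chloride and displaces it with inversion, forming C2–C1'. The closest known reaction type is the Matteson homologation of chiral diol boronic esters with LiCHCl2 followed by Grignard displacement of the α-chloride, applied here for the second time in succession, now to a 1-arylethyl boronic ester. No ring closes in this step. The new stereocentre C2 is controlled by the (R,R)-diol: in the ZnCl2-bound borate 16 one of the two diastereotopic chlorides is placed anti to the migrating group, which gives the (1S)-chloride 17, and the aryl migration inverts it to the (1R) centre of 19. The step needs diastereoselection at the CHCl carbon, carbon migration in preference to ring-expanding oxygen migration in 18, and no chloride-induced epimerisation of 17; the C2-symmetric diol, the high migratory aptitude of an aryl group and the chloride-binding ZnCl2 secure these in that order. C3 was set by the same diol in step 5, so the second induction repeats the first and any stereochemical error appears as a diastereomer.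

Step 8
Reactants: 19 (4R,5R)-2-[(1R,2R)-2-[2-(benzyloxy)-5-(1,3-dioxolan-2-yl)-3-methoxyphenyl]-1-(3,4-dimethoxyphenyl)propyl]-4,5-dicyclohexyl-1,3,2-dioxaborolane
Product: 20 2-[(1R,2R)-1-[(4R,5R)-4,5-dicyclohexyl-1,3,2-dioxaborolan-2-yl]-1-(3,4-dimethoxyphenyl)propan-2-yl]-4-(1,3-dioxolan-2-yl)-6-methoxyphenol
Conditions: H2 (1 atm), Pd/C, EtOAc, rt
Reagents that add atoms: none
Why: Hydrogenolysis of the aryl benzyl ether over palladium. At this stage C2 carries boron and not oxygen, so no benzylic C–O bond at C2 can be cleaved; the C–B bond, the acetal and both stereocentres should be untouched.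

Step 9
Reactants: 20 2-[(1R,2R)-1-[(4R,5R)-4,5-dicyclohexyl-1,3,2-dioxaborolan-2-yl]-1-(3,4-dimethoxyphenyl)propan-2-yl]-4-(1,3-dioxolan-2-yl)-6-methoxyphenol
Product: 21 2-[(1R,2S)-1-(3,4-dimethoxyphenyl)-1-hydroxypropan-2-yl]-4-(1,3-dioxolan-2-yl)-6-methoxyphenol
Conditions: H2O2 (30% aq.), NaOH (aq.), THF, 0 °C to rt
Reagents that add atoms: hydrogen peroxide, OO
Why: Oxidation of the C–B bond by hydroperoxide (1,2-shift of carbon from boron to oxygen) proceeds with retention at C2. The acetal prevents a Dakin oxidation of the aldehyde, and diol 4 is recovered.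

Step 10
Reactants: 21 2-[(1R,2S)-1-(3,4-dimethoxyphenyl)-1-hydroxypropan-2-yl]-4-(1,3-dioxolan-2-yl)-6-methoxyphenol
Product: 23 (2S,3S)-2-(3,4-dimethoxyphenyl)-7-methoxy-3-methyl-2,3-dihydro-1-benzofuran-5-carbaldehyde, via dioxolane-protected dihydrobenzofuran 22 (not isolated)
Conditions: PPh3, DIAD, THF, 0 °C to rt; then 1 M aq. HCl, rt
Reagents that add atoms: water, O
Why: Intramolecular Mitsunobu etherification: the benzylic alcohol is activated as its alkoxyphosphonium salt and displaced by the phenoxide in a 5-exo-tet closure with inversion at C2, which places ring C trans to the C3 methyl group. Dilute acid then hydrolyses the dioxolane of 22 in the same flask.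

Step 11
Reactants: 23 (2S,3S)-2-(3,4-dimethoxyphenyl)-7-methoxy-3-methyl-2,3-dihydro-1-benzofuran-5-carbaldehyde
Product: 24 ethyl (2E)-3-[(2S,3S)-2-(3,4-dimethoxyphenyl)-7-methoxy-3-methyl-2,3-dihydro-1-benzofuran-5-yl]prop-2-enoate
Conditions: Ph3P=CHCO2Et, toluene, 80 °C
Reagents that add atoms: ethyl (triphenylphosphoranylidene)acetate, CCOC(=O)C=P(c1ccccc1)(c1ccccc1)c1ccccc1
Why: Wittig olefination of an aryl aldehyde with a stabilised ylide, which should give the (E)-cinnamate. The conditions are neutral and do not touch C2.

Step 12
Reactants: 24 ethyl (2E)-3-[(2S,3S)-2-(3,4-dimethoxyphenyl)-7-methoxy-3-methyl-2,3-dihydro-1-benzofuran-5-yl]prop-2-enoate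
Product: 25 (2E)-3-[(2S,3S)-2-(3,4-dimethoxyphenyl)-7-methoxy-3-methyl-2,3-dihydro-1-benzofuran-5-yl]prop-2-en-1-ol
Conditions: DIBAL-H, toluene, −78 °C
Reagents that add atoms: none
Why: 1,2-Reduction of the α,β-unsaturated ester by diisobutylaluminium hydride should give the allylic alcohol without touching the alkene or the benzylic ether of ring B.

## Compound list

1 | 5-bromovanillin (3-bromo-4-hydroxy-5-methoxybenzaldehyde) | O=Cc1cc(Br)c(O)c(OC)c1 | starting material
2 | 4-(benzyloxy)-3-bromo-5-methoxybenzaldehyde | O=Cc1cc(Br)c(OCc2ccccc2)c(OC)c1 | intermediate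
3 | 2-[4-(benzyloxy)-3-bromo-5-methoxyphenyl]-1,3-dioxolane | COc1cc(C2OCCO2)cc(Br)c1OCc1ccccc1 | intermediate
4 | (1R,2R)-1,2-dicyclohexylethane-1,2-diol | O[C@H](C1CCCCC1)[C@H](O)C1CCCCC1 | starting material
5 | [2-(benzyloxy)-5-(1,3-dioxolan-2-yl)-3-methoxyphenyl]lithium | [Li]c1cc(C2OCCO2)cc(OC)c1OCc1ccccc1 | intermediate
6 | lithium [2-(benzyloxy)-5-(1,3-dioxolan-2-yl)-3-methoxyphenyl]tri(propan-2-yloxy)borate | [Li+].CC(C)O[B-](OC(C)C)(OC(C)C)c1cc(C2OCCO2)cc(OC)c1OCc1ccccc1 | intermediate
7 | (4R,5R)-2-[2-(benzyloxy)-5-(1,3-dioxolan-2-yl)-3-methoxyphenyl]-4,5-dicyclohexyl-1,3,2-dioxaborolane | COc1cc(C2OCCO2)cc(B2O[C@H](C3CCCCC3)[C@@H](C3CCCCC3)O2)c1OCc1ccccc1 | intermediate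
8 | dichloromethane | ClCCl | starting material
9 | dichloromethyllithium | [Li]C(Cl)Cl | intermediate
10 | lithium (4R,5R)-2-[2-(benzyloxy)-5-(1,3-dioxolan-2-yl)-3-methoxyphenyl]-4,5-dicyclohexyl-2-(dichloromethyl)-1,3,2-dioxaborolan-2-uide | [Li+].ClC(Cl)[B-]1(c2cc(C3OCCO3)cc(OC)c2OCc2ccccc2)O[C@H](C2CCCCC2)[C@@H](C2CCCCC2)O1 | intermediate
11 | (4R,5R)-2-[(S)-[2-(benzyloxy)-5-(1,3-dioxolan-2-yl)-3-methoxyphenyl](chloro)methyl]-4,5-dicyclohexyl-1,3,2-dioxaborolane | Cl[C@@H](B1O[C@H](C2CCCCC2)[C@@H](C2CCCCC2)O1)c1cc(C2OCCO2)cc(OC)c1OCc1ccccc1 | intermediate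
12 | bromomagnesium (4R,5R)-2-[(S)-[2-(benzyloxy)-5-(1,3-dioxolan-2-yl)-3-methoxyphenyl](chloro)methyl]-4,5-dicyclohexyl-2-methyl-1,3,2-dioxaborolan-2-uide | Cl[C@@H]([B-]1(C)O[C@H](C2CCCCC2)[C@@H](C2CCCCC2)O1)c1cc(C2OCCO2)cc(OC)c1OCc1ccccc1.[Mg+]Br | intermediate
13 | (4R,5R)-2-[(1S)-1-[2-(benzyloxy)-5-(1,3-dioxolan-2-yl)-3-methoxyphenyl]ethyl]-4,5-dicyclohexyl-1,3,2-dioxaborolane | C[C@H](B1O[C@H](C2CCCCC2)[C@@H](C2CCCCC2)O1)c1cc(C2OCCO2)cc(OC)c1OCc1ccccc1 | intermediate
14 | 4-bromo-1,2-dimethoxybenzene | COc1ccc(Br)cc1OC | starting material
15 | 3,4-dimethoxyphenylmagnesium bromide | COc1ccc([Mg]Br)cc1OC | intermediate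
16 | lithium (4R,5R)-2-[(1S)-1-[2-(benzyloxy)-5-(1,3-dioxolan-2-yl)-3-methoxyphenyl]ethyl]-4,5-dicyclohexyl-2-(dichloromethyl)-1,3,2-dioxaborolan-2-uide | C[C@H]([B-]1(C(Cl)Cl)O[C@H](C2CCCCC2)[C@@H](C2CCCCC2)O1)c1cc(C2OCCO2)cc(OC)c1OCc1ccccc1.[Li+] | intermediate
17 | (4R,5R)-2-[(1S,2S)-2-[2-(benzyloxy)-5-(1,3-dioxolan-2-yl)-3-methoxyphenyl]-1-chloropropyl]-4,5-dicyclohexyl-1,3,2-dioxaborolane | C[C@H]([C@@H](Cl)B1O[C@H](C2CCCCC2)[C@@H](C2CCCCC2)O1)c1cc(C2OCCO2)cc(OC)c1OCc1ccccc1 | intermediate
18 | bromomagnesium (4R,5R)-2-[(1S,2S)-2-[2-(benzyloxy)-5-(1,3-dioxolan-2-yl)-3-methoxyphenyl]-1-chloropropyl]-4,5-dicyclohexyl-2-(3,4-dimethoxyphenyl)-1,3,2-dioxaborolan-2-uide | C[C@H]([C@@H](Cl)[B-]1(c2ccc(OC)c(OC)c2)O[C@H](C2CCCCC2)[C@@H](C2CCCCC2)O1)c1cc(C2OCCO2)cc(OC)c1OCc1ccccc1.[Mg+]Br | intermediate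
19 | (4R,5R)-2-[(1R,2R)-2-[2-(benzyloxy)-5-(1,3-dioxolan-2-yl)-3-methoxyphenyl]-1-(3,4-dimethoxyphenyl)propyl]-4,5-dicyclohexyl-1,3,2-dioxaborolane | COc1ccc([C@H](B2O[C@H](C3CCCCC3)[C@@H](C3CCCCC3)O2)[C@@H](C)c2cc(C3OCCO3)cc(OC)c2OCc2ccccc2)cc1OC | intermediate
20 | 2-[(1R,2R)-1-[(4R,5R)-4,5-dicyclohexyl-1,3,2-dioxaborolan-2-yl]-1-(3,4-dimethoxyphenyl)propan-2-yl]-4-(1,3-dioxolan-2-yl)-6-methoxyphenol | COc1ccc([C@H](B2O[C@H](C3CCCCC3)[C@@H](C3CCCCC3)O2)[C@@H](C)c2cc(C3OCCO3)cc(OC)c2O)cc1OC | intermediate
21 | 2-[(1R,2S)-1-(3,4-dimethoxyphenyl)-1-hydroxypropan-2-yl]-4-(1,3-dioxolan-2-yl)-6-methoxyphenol | COc1ccc([C@H](O)[C@@H](C)c2cc(C3OCCO3)cc(OC)c2O)cc1OC | intermediate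
22 | 2-[(2S,3S)-2-(3,4-dimethoxyphenyl)-7-methoxy-3-methyl-2,3-dihydro-1-benzofuran-5-yl]-1,3-dioxolane | COc1ccc([C@H]2Oc3c(OC)cc(C4OCCO4)cc3[C@@H]2C)cc1OC | intermediate
23 | (2S,3S)-2-(3,4-dimethoxyphenyl)-7-methoxy-3-methyl-2,3-dihydro-1-benzofuran-5-carbaldehyde | COc1ccc([C@H]2Oc3c(OC)cc(C=O)cc3[C@@H]2C)cc1OC | intermediate
24 | ethyl (2E)-3-[(2S,3S)-2-(3,4-dimethoxyphenyl)-7-methoxy-3-methyl-2,3-dihydro-1-benzofuran-5-yl]prop-2-enoate | COc1ccc([C@H]2Oc3c(OC)cc(/C=C/C(=O)OCC)cc3[C@@H]2C)cc1OC | intermediate
25 | (2E)-3-[(2S,3S)-2-(3,4-dimethoxyphenyl)-7-methoxy-3-methyl-2,3-dihydro-1-benzofuran-5-yl]prop-2-en-1-ol | COc1ccc([C@H]2Oc3c(OC)cc(/C=C/CO)cc3[C@@H]2C)cc1OC | target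

## Step count and risk

Total step count: 12. Longest linear sequence: 10 steps (steps 1, 2, 3, 5 and 7 to 12, from 1). Steps 4 and 6 prepare the carbenoid and the Grignard reagent in side branches. Step 4 is carried out twice, immediately before step 5 and again immediately before step 7, because 9 cannot be stored.

**Step 7 (key step).**
- Risk: capture of the hindered secondary benzylic boronic ester 13 by the short-lived carbenoid 9 may be slow, so that thermal decay of the carbenoid competes. Displacement in the β-branched chloride 17 may also be sluggish, so that oxygen migration or chloride-exchange epimerisation at C2 competes with aryl migration.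
- Fallback: set out from 13 and run only the first half of step 7 to chloride 17. Oxidise 17 with hydrogen peroxide buffered by NaHCO3, which converts an α-chloro boronic ester into the aldehyde, to give (2S)-2-[2-(benzyloxy)-5-(1,3-dioxolan-2-yl)-3-methoxyphenyl]propanal F1. Add 15 at −78 °C; by the Felkin–Anh model the aryl group should enter anti to ring A and give mainly the syn carbinol (1R,2S)-2-[2-(benzyloxy)-5-(1,3-dioxolan-2-yl)-3-methoxyphenyl]-1-(3,4-dimethoxyphenyl)propan-1-ol F2. Hydrogenolysis of the benzyl ether of F2 (H2, Pd/C, EtOAc, stopped at one equivalent of hydrogen) returns to the route at 21. Dichloromethane still supplies C2, but its configuration then rests on substrate control.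

**Step 5.**
- Risk: chloride 11 is benzylic and carries an ortho alkoxy group, so exchange with free chloride (ionisation and return) can erode the configuration at the future C3 before the methyl group is delivered.
- Fallback: lithiation–borylation from 7, which never passes through a benzylic chloride. Deprotonate ethyl N,N-diisopropylcarbamate with s-BuLi and (+)-sparteine in Et2O at −78 °C to give (1R)-1-lithioethyl N,N-di(propan-2-yl)carbamate F3. If the usual course holds (pro-S deprotonation with (−)-sparteine), (+)-sparteine is the enantiomer needed here. Add 7, which captures F3 with retention as the lithium borate complex F4. Warming with MgBr2·OEt2 induces aryl migration with inversion and loss of the carbamate, which returns to the route at 13.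

**Step 10.**
- Risk: the alkoxyphosphonium intermediate sits on an electron-rich benzylic carbon and may ionise. This would cost stereospecificity at C2 or give the stilbene by elimination across C2–C3.
- Fallback: abandon the SN2 closure and close ring B under thermodynamic control. Treat 21 with a catalytic sulfonic acid in wet CH2Cl2 at low temperature. This ionises C2, lets the adjacent phenol capture the cation to give the more stable trans ring, and hydrolyses the dioxolane in the same operation, returning to the route at 23. No compound outside the list is made; the weakness is possible loss of H3 from the cation.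

**Step 3.**
- Risk: aryllithium 5 may be quenched before it reaches the borate, by proton transfer from the benzylic CH2 of its own ortho benzyloxy group followed by anion rearrangement. This would give debrominated or rearranged material.
- Fallback: replace the lithium route by palladium-catalysed borylation. Treat 3 with Pd(OAc)2, 2-dicyclohexylphosphino-2',4',6'-triisopropylbiphenyl, B2(OH)4 and KOAc in EtOH at 80 °C to give [2-(benzyloxy)-5-(1,3-dioxolan-2-yl)-3-methoxyphenyl]boronic acid F5. Condense F5 with diol 4 over MgSO4 in Et2O, which returns to the route at 7.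

## Further compounds

F1 | step 7 | (2S)-2-[2-(benzyloxy)-5-(1,3-dioxolan-2-yl)-3-methoxyphenyl]propanal | C[C@H](C=O)c1cc(C2OCCO2)cc(OC)c1OCc1ccccc1
F2 | step 7 | (1R,2S)-2-[2-(benzyloxy)-5-(1,3-dioxolan-2-yl)-3-methoxyphenyl]-1-(3,4-dimethoxyphenyl)propan-1-ol | COc1ccc([C@H](O)[C@@H](C)c2cc(C3OCCO3)cc(OC)c2OCc2ccccc2)cc1OC
F3 | step 5 | (1R)-1-lithioethyl N,N-di(propan-2-yl)carbamate | C[C@@H]([Li])OC(=O)N(C(C)C)C(C)C
F4 | step 5 | lithium (4R,5R)-2-[2-(benzyloxy)-5-(1,3-dioxolan-2-yl)-3-methoxyphenyl]-4,5-dicyclohexyl-2-[(1R)-1-{[di(propan-2-yl)carbamoyl]oxy}ethyl]-1,3,2-dioxaborolan-2-uide | C[C@@H]([B-]1(c2cc(C3OCCO3)cc(OC)c2OCc2ccccc2)O[C@H](C2CCCCC2)[C@@H](C2CCCCC2)O1)OC(=O)N(C(C)C)C(C)C.[Li+]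
F0 | step 10 | none | none
F5 | step 3 | [2-(benzyloxy)-5-(1,3-dioxolan-2-yl)-3-methoxyphenyl]boronic acid | COc1cc(C2OCCO2)cc(B(O)O)c1OCc1ccccc1
A1 | alternative 1 | methyl 2-[5-bromo-2-[(3,4-dimethoxyphenyl)methoxy]-3-methoxyphenyl]-2-diazoacetate | COC(=O)C(=[N+]=[N-])c1cc(Br)cc(OC)c1OCc1ccc(OC)c(OC)c1
A2 | alternative 1 | methyl (2S,3R)-5-bromo-2-(3,4-dimethoxyphenyl)-7-methoxy-2,3-dihydro-1-benzofuran-3-carboxylate | COc1ccc([C@H]2Oc3c(OC)cc(Br)cc3[C@H]2C(=O)OC)cc1OC
A3 | alternative 2 | (4S,5S)-5-(3,4-dimethoxyphenyl)-4-methyloxolan-2-one | COc1ccc([C@H]2OC(=O)C[C@@H]2C)cc1OC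
A4 | alternative 2 | tert-butyl{[(4S,5S)-5-(3,4-dimethoxyphenyl)-4-methyl-4,5-dihydrofuran-2-yl]oxy}dimethylsilane | COc1ccc([C@H]2OC(O[Si](C)(C)C(C)(C)C)=C[C@@H]2C)cc1OC
A5 | alternative 2 | methyl 3-bromo-2-oxo-2H-pyran-5-carboxylate | COC(=O)C1=COC(=O)C(Br)=C1
A6 | alternative 2 | methyl (2S,3S)-7-bromo-2-(3,4-dimethoxyphenyl)-3-methyl-2,3-dihydro-1-benzofuran-5-carboxylate | COc1ccc([C@H]2Oc3c(Br)cc(C(=O)OC)cc3[C@@H]2C)cc1OC
A7 | alternative 3 | (3R)-2-(3,4-dimethoxyphenyl)-3-(5-formyl-2-hydroxy-3-methoxyphenyl)butanoic acid | C[C@H](C(C(=O)O)c1ccc(OC)c(OC)c1)c1cc(C=O)cc(OC)c1O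
A8 | alternative 3 | (2S,3S)-2-(3,4-dimethoxyphenyl)-7-methoxy-3-methyl-2,3-dihydro-1-benzofuran-5-carbaldehyde | COc1ccc([C@H]2Oc3c(OC)cc(C=O)cc3[C@@H]2C)cc1OC
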